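Two partners sit in each bis adduct, so a charge of one coupling partner per substrate cannot turn more than 50.0 % of the substrate into bis adduct. The same count gives a sharper rule. A consumed partner lands on fresh substrate or on a mono adduct. So bis adduct equals the allowance, less substrate used, less partner left, in percent of the substrate charged. The partner allowance is the partner charge over the substrate charge, 100 % in these flasks.

| flask | substrate | coupling partner | temperature | remark | time |
|---|---|---|---|---|---|
| Saturday's | 0.050 M | 0.050 M | −5 °C | run made earlier |  |
| Wednesday's | 0.070 M | 0.050 M | 6 °C | run made earlier |  |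
| Friday's | 0.11 M | 0.050 M | −5 °C | run made earlier |  |
| Thursday's | 0.050 M | 0.025 M | 6 °C | run made earlier |  |
| oak | 0.050 M (fed, over 1.5 h) | 0.0500 M |  | the addition at −20 °C, then warmed to 0 °C; the feed brings no volume worth counting | 4.0 h |
| ash | 0.050 M | 0.0500 M |  | everything together at the start at −20 °C, warmed to 0 °C at 1.5 h | 4.0 h |
| birch | 0.050 M (fed, over 1.5 h) | 0.0500 M | 0 °C | all else is in the flask from the start; the feed brings no volume worth counting | 4.0 h |
| elm | 0.050 M | 0.0500 M (fed, over 1.5 h) | 0 °C | all else is in the flask from the start; the feed brings no volume worth counting | 4.0 h |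
| cedar | 0.050 M | 0.0500 M | 0 °C | everything together at the start | 4.0 h |

- Saturday's (time / h: bis adduct / %, single product / %): 0.333: 21.2, 10.6; 0.667: 25.9, 5.9; 1.00: 27.2, 3.3; 2.00: 27.8, 1.2; 4.00: 28.0, 0.8
- Wednesday's (time / h: bis adduct / %, single product / %): 0.667: 14.6, 1.0; 1.33: 15.4, 0.4; 2.00: 15.4, 1.0; 2.50: 16.0, 0.8; 3.00: 14.9, 0.5
- Friday's (time / h: bis adduct / %, single product / %): 0.250: 7.9, 10.1; 0.833: 7.5, 1.8; 1.33: 7.3, 0.9; 2.50: 7.9, 0.9; 3.00: 8.0, 0.4
- Thursday's (time / h: bis adduct / %, single product / %): 0.250: 7.1, 4.2; 0.500: 7.5, 1.0; 0.833: 7.4, 1.0; 1.50: 7.7, 0.8; 3.00: 7.2, 0.9

(readings scatter by 0.3 percentage points)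



- the flask that comes out highest in amount of bis adduct, in percent of the substrate charged; "all alike" if 1.5 percentage points covers them all (oak / ash / birch / elm / cedar / all alike)
- amount of bis adduct at the end, in percent of the substrate charged, oak
- amount of bis adduct at the end, in percent of the substrate charged, ash
- amount of bis adduct at the end, in percent of the substrate charged, birch
- amount of bis adduct at the end, in percent of the substrate charged, elm
- amount of bis adduct at the end, in percent of the substrate charged, cedar

Saturday's run levels at 28.0 %. Taking [coupling partner] as nil at that reading, substrate used is the allowance less the reading, so a share of about 0.389 of the mono adducts reads as taking a second partner. Held for a fed flask at 0 °C, that share gives 28.0 %.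

The share is the weak link: it was read from one way of charging. Friday's single product falls while its bis adduct stands still, which reads a loss of 2.96 /h. Saturday's rise in bis adduct between its first two readings reads a capture of 1.71 /h. The allowance, with the lost single product counted, puts [coupling partner] there near 0.0162 M, so the constant reads 105 /M/h. Take [coupling partner] through a feed as 0.0250 M and let capture and loss shift alike with temperature. The share then becomes 0.470, higher than before, and a substrate feed gives about 32.0 %.

The forecast differs from this reckoning. It named ash as highest, with oak 28 %, ash 29.5 %, birch 25 %, elm 14 % and cedar 27 %, holding that “Feeding substrate gains little, because the dilute single product decays”.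

The flasks give oak 29.6 %, ash 29.2 %, birch 33.2 %, elm 20.9 % and cedar 27.0 %; highest is birch.

    substrate + coupling partner → single product (k = 2.00 /M/min, Ea = 52.0 kJ/mol)
    single product → over-reaction product (k = 0.00770 /min, Ea = 88.0 kJ/mol)
    single product ⇌ isomer of the product (K = 22.0, k = 0.0800 /min, Ea = 78.0 kJ/mol, ΔH = −17.0 kJ/mol)
    substrate + coupling partner → other mono adduct (k = 1.10 /M/min, Ea = 50.0 kJ/mol)
    coupling partner + single product → bis adduct (k = 4.90 /M/min, Ea = 48.0 kJ/mol)
    coupling partner + other mono adduct → bis adduct (k = 1.40 /M/min, Ea = 58.0 kJ/mol)
    (constants at 0 °C)

The mean [coupling partner] over the first 1.5 h is 0.0234 M in birch, against 0.00435 M in elm. Birch ends 12 percentage points above elm, and the largest single effect on that gap comes from the step of coupling partner and single product to bis adduct: without that step the gap is 4.2 points. The coupling partner, the limiting reagent, ends birch at 0 % of its charge, so the allowance less 66.8 % of substrate used gives 33.2 %. In a neighbour like birch with 0.085 M of coupling partner, the allowance is 170 %. Less 97.6 % of substrate used and 2.55 % of partner left, it gives 69.9 %; that flask shows 69.9 %.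

The runs are simulated with constants of no real substance; noise was put on by code.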